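## Retrosynthetic overview

1. The C2 carbinol C(CH3)2OH is cut back to a methyl ester (two C–CH3 bonds from a Grignard reagent), so no prenyl group has to be oxidised.
2. The strategy rests on one run of atoms in the six-membered ring: C3a (quaternary, prenylated), C7a bearing O1, and C7 (prenylated). This run is C3, C4(–O4) and C5 of deoxycohumulone, a flat acylphloroglucinol whose two prenylated carbons are symmetry-equivalent and flank the only oxygen not chelated to the isobutyryl C=O.
3. Furan atoms C3 and C2 and the ester carbon come from methyl 2-bromoacrylate. C3a–C3 forms by dearomative Michael addition and O1–C2 by SN2, in one flask under a chiral ammonium cation.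
4. Deoxycohumulone comes from phloroglucinol by Friedel–Crafts acylation and double C-prenylation.
5. Ring order: the carbocycle is bought as the arene and dearomatised in the key step, the dihydrofuran closes in that same step, and no ring is formed afterwards.

Key step: step 3

Remark (locants): in 5 the isobutyryl-bearing ring carbon is C1, the oxygens sit on C2, C4 and C6, and the prenyl groups on C3 and C5. The bicyclic compounds are numbered as benzofurans (O1, C2, C3, C3a, C4–C7, C7a).

Remark (assumption): the sense of induction of the ammonium ion pair cannot be derived from first principles. The cinchonidinium salt is written, and the first run is to be assigned by ECD or anomalous-dispersion X-ray. If it gives the 3aR series, the cinchoninium pseudoenantiomer replaces it with nothing else changed.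

Remark: dearomatised compounds are drawn in the 6-hydroxy-4-oxo tautomer of the target SMILES. Compound 6 is taken as a purchasable stabilised monomer, freed from stabiliser just before use.

## Route

Step 1
Reactants: 1 phloroglucinol; 2 isobutyryl chloride
Product: 3 phlorisobutyrophenone (1-(2,4,6-trihydroxyphenyl)-2-methylpropan-1-one)
Conditions: AlCl3 (4 equiv), PhNO2, 65 °C; ice/1 M HCl
Reagents that add atoms: isobutyryl chloride (2), CC(C)C(=O)Cl
Why: Friedel–Crafts C-acylation of a very electron-rich arene, in which the first acyl group, held in an aluminium chelate with the flanking phenoxides, deactivates the ring enough to stop at the monoketone, and any aryl ester formed first is brought to the same ketone by Fries rearrangement.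

Step 2
Reactants: 3 phlorisobutyrophenone; 4 prenyl bromide (1-bromo-3-methylbut-2-ene)
Product: 5 deoxycohumulone (1-[2,4,6-trihydroxy-3,5-bis(3-methylbut-2-enyl)phenyl]-2-methylpropan-1-one)
Conditions: 4 (2.0 equiv), aq KOH (2.1 equiv), Ar, 0 °C to rt; 1 M HCl; SiO2
Reagents that add atoms: prenyl bromide (4), CC(C)=CCBr
Why: C-alkylation of an ambident phenoxide, in which water solvates the oxygens and steers the soft allylic bromide to the two free ring carbons, while two equivalents of 4 and low temperature hold back the dearomatising third prenylation, and mono- and triprenyl material is removed on silica.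

Step 3
Reactants: 5 deoxycohumulone; 6 methyl 2-bromoacrylate
Product: 8 methyl (2S,3aS)-6-hydroxy-5-isobutyryl-3a,7-bis(3-methylbut-2-enyl)-4-oxo-2,3,3a,4-tetrahydrobenzofuran-2-carboxylate (ester trans to the angular prenyl), via bromo ester Michael adduct 7 (not isolated)
Conditions: 6 (1.2 equiv, slow addition), O-allyl-N-(9-anthracenylmethyl)cinchonidinium bromide (10 mol %), ground Cs2CO3 (3 equiv), 4 Å MS, degassed PhMe/CH2Cl2, Ar, −40 °C; then Bu4NBr (20 mol %), to 0 °C; cold 1 M HCl
Reagents that add atoms: methyl 2-bromoacrylate (6), C=C(Br)C(=O)OC
Why: Proposed new method: the ion-paired phloroglucinolate of 5 should attack the CH2 terminus of 6 through prenyl-bearing C3, which gives up aromaticity and creates the quaternary carbon, and the resulting bromo ester enolate is quenched by an acidic ring OH to leave the lupulone-type enolate 7. The closest known reaction types are the chiral phase-transfer alkylative dearomatisation–annulation of 3,5-diprenyl acylphloroglucinols with acrylate- and enal-type acceptors and the Michael/O-alkylation (interrupted Feist–Benary) annulation of cyclic 1,3-diones with 2-bromoacrylates, and what has not been shown is their combination on an arene. The dihydrofuran ring closes second, by 5-exo-tet SN2 displacement of bromide at the ester α-carbon by enolate oxygen O4 (C3a–C3 bond first, O1–C2 bond second), while an oxygen-first sequence is a reversible dead end, since the oxa-Michael adduct could only close at carbon through an enolendo-type geometry in which a short tether anchored in the ring plane must reach the π face of the adjacent carbon. C3a is controlled by the chiral cation: the C2 axis of the anion makes C3 on one face identical with C5 on the other, so no regiochemical question arises, but on any one face C3 and C5 are enantiotopic and the tight ion pair in the non-polar medium has to choose between them. C2 is controlled in the closure under Curtin–Hammett conditions: degenerate bromide exchange scrambles the CHBr epimers of 7 (Bu4NBr is added only after the C–C step so that an achiral cation cannot compete in the enantiodetermining event, and exchange is preferred to enolisation, which would reopen the retro-Michael path), and the R bromide, which places CO2Me anti to the angular prenyl standing perpendicular to the bicycle, should close faster and with inversion to 2S. The step also needs O4 to win over O2 and C5, which the substrate secures because O2 and O6 are tied to the isobutyryl carbonyl by hydrogen bond or caesium chelation and closure at O4 leaves that acyl-enol triketone intact, whereas C5 attack would have to build a bicyclo[3.2.1]octanetrione through a badly aligned SN2 trajectory.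

Step 4
Reactants: 8 methyl (2S,3aS)-tetrahydrobenzofuran-2-carboxylate; 9 methylmagnesium bromide
Product: 11 (2S,3aS)-6-hydroxy-2-(2-hydroxypropan-2-yl)-5-isobutyryl-3a,7-bis(3-methylbut-2-enyl)-3,3a-dihydrobenzofuran-4(2H)-one (CNP0361579.1), via methyl ketone 10 (not isolated)
Conditions: 8 added to MeMgBr (6 equiv), THF, −78 to 0 °C; cold 1 M HCl
Reagents that add atoms: methylmagnesium bromide (9), C[Mg]Br
Why: Double Grignard addition to an ester, in which the first equivalent turns the acidic acyl-enol into a magnesium triketonate whose delocalised charge switches off C4=O, C6=O, the isobutyryl C=O and the vinylogous ester carbon C7a, so the α-alkoxy ester activated by O1–Mg chelation is the only electrophile left, while C2 is not a reacting centre and C3a is quaternary, so both configurations are carried through.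

## Compound list

1 | phloroglucinol | Oc1cc(O)cc(O)c1 | starting material
2 | isobutyryl chloride | CC(C)C(=O)Cl | starting material
3 | phlorisobutyrophenone | CC(C)C(=O)c1c(O)cc(O)cc1O | intermediate
4 | prenyl bromide | CC(C)=CCBr | starting material
5 | deoxycohumulone | CC(C)C(=O)c1c(O)c(CC=C(C)C)c(O)c(CC=C(C)C)c1O | intermediate
6 | methyl 2-bromoacrylate | C=C(Br)C(=O)OC | starting material
7 | methyl (2R)-2-bromo-3-[(1S)-2,4-dihydroxy-5-isobutyryl-1,3-bis(3-methylbut-2-enyl)-6-oxocyclohexa-2,4-dien-1-yl]propanoate (present as its enolate; the CHBr epimers interconvert, the productive R epimer is drawn) | CC(C)=CCC1=C(O)[C@@](C[C@@H](Br)C(=O)OC)(CC=C(C)C)C(=O)C(C(=O)C(C)C)=C1O | intermediate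
8 | methyl (2S,3aS)-6-hydroxy-5-isobutyryl-3a,7-bis(3-methylbut-2-enyl)-4-oxo-2,3,3a,4-tetrahydrobenzofuran-2-carboxylate | CC(C)=CCC1=C2O[C@H](C(=O)OC)C[C@]2(CC=C(C)C)C(=O)C(C(=O)C(C)C)=C1O | intermediate
9 | methylmagnesium bromide | C[Mg]Br | starting material
10 | (2S,3aS)-2-acetyl-6-hydroxy-5-isobutyryl-3a,7-bis(3-methylbut-2-enyl)-3,3a-dihydrobenzofuran-4(2H)-one | CC(C)=CCC1=C2O[C@H](C(C)=O)C[C@]2(CC=C(C)C)C(=O)C(C(=O)C(C)C)=C1O | intermediate
11 | (2S,3aS)-6-hydroxy-2-(2-hydroxypropan-2-yl)-5-isobutyryl-3a,7-bis(3-methylbut-2-enyl)-3,3a-dihydrobenzofuran-4(2H)-one | CC(C)=CCC1=C2O[C@H](C(C)(C)O)C[C@]2(CC=C(C)C)C(=O)C(C(=O)C(C)C)=C1O | target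

Total step count: 4
Longest linear sequence: 4 (1 to 3 to 5 to 8 to 11)

## Steps most likely to fail

**1. Step 3.**
- What may go wrong:
  - The ion pair may differentiate the enantiotopic positions too weakly.
  - The ring may close through the chelated oxygen.
  - Closure may outrun bromide exchange, so that the trans preference is lost.
  - The acceptor may polymerise anionically.
- Fallback (known chemistry, from 5 to 11):
  - Compound 5 is prenylated a third time with 4 (NaOMe, MeOH, 0 °C). This is the classical dearomatising C-alkylation of the hop β-acid series and gives colupulone F1.
  - One equivalent of mCPBA (NaHCO3, CH2Cl2, 0 °C) epoxidises, among the three side chains, one of the geminal prenyl groups to give the racemic epoxide F2.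
  - K2CO3 in MeOH opens F2 5-exo-tet at the secondary carbon through O4 with inversion.
  - Silica gel removes the cis isomer F3 and the products of epoxidation at the other prenyl group.
  - Preparative chromatography on a chiral stationary phase parts 11 from its mirror image F4.
  - The route is rejoined at 11, and step 4 is then not needed.

**2. Step 4.**
- What may go wrong:
  - Deprotonation at C2 may compete with addition. This leads to epimerisation or to a retro-Michael opening of the C3–C3a bond with rearomatisation.
  - The reaction may stall at the ketone stage.
- Fallback (from 8, rejoining at 10 and going on to 11):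
  - AlMe3/MeNHOMe·HCl (CH2Cl2, 0 °C) converts the ester into the Weinreb amide F5.
  - MeMgBr (THF, −78 °C) gives a chelated tetrahedral adduct that survives until the quench and releases ketone 10, which is now isolated.
  - The non-basic methylcerium reagent (MeLi/CeCl3, THF, −78 °C) then adds once to give 11. The double addition is thus split into two single additions, neither of which exposes an enolisable carbonyl to excess strong base.

**3. Step 2.**
- What may go wrong:
  - Under- and over-alkylation may follow statistics.
  - O-alkylation may occur.
  - The electron-rich product may autoxidise in base.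
- Fallback (from 3 to 5):
  - Acid-catalysed Friedel–Crafts prenylation with 2-methylbut-3-en-2-ol (2 equiv) and BF3·OEt2 in dioxane at rt is used instead.
  - The neutral ring is attacked by the dimethylallyl cation, so the phenoxide-dependent O-alkylation and geminal dialkylation are closed off.
  - Short contact time limits chroman formation.
  - This fallback makes no compound outside the list (F0).

## Further compounds

F1 | step 3 | colupulone (3,5-dihydroxy-2-isobutyryl-4,6,6-tris(3-methylbut-2-enyl)cyclohexa-2,4-dien-1-one) | CC(C)C(=O)C1=C(O)C(CC=C(C)C)=C(O)C(CC=C(C)C)(CC=C(C)C)C1=O
F2 | step 3 | colupulone mono-epoxide at one geminal prenyl group (racemic; drawn as the quaternary-S, epoxide-R enantiomer that leads to 11) | CC(C)=CCC1=C(O)[C@@](C[C@H]2OC2(C)C)(CC=C(C)C)C(=O)C(C(=O)C(C)C)=C1O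
F3 | step 3 | cis isomer of 11 (racemic; drawn as 2S,3aR) | CC(C)=CCC1=C2O[C@H](C(C)(C)O)C[C@@]2(CC=C(C)C)C(=O)C(C(=O)C(C)C)=C1O
F4 | step 3 | mirror image of 11 (2R,3aR) | CC(C)=CCC1=C2O[C@@H](C(C)(C)O)C[C@@]2(CC=C(C)C)C(=O)C(C(=O)C(C)C)=C1O
F5 | step 4 | (2S,3aS)-N-methoxy-N-methyl carboxamide corresponding to 8 (Weinreb amide) | CC(C)=CCC1=C2O[C@H](C(=O)N(C)OC)C[C@]2(CC=C(C)C)C(=O)C(C(=O)C(C)C)=C1O
F0 | step 2 | none | none
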